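All constants were chosen freely; the flask was simulated.

Late readings are not asked for here: each flask is read at 30 s.

| flask | solid substrate | gas | time | remark | temperature |
|---|---|---|---|---|---|
| summer | 0.010 M | 4.5 mM (held) | 30 s | at 50 °C until 15 s, from then on at 0 °C |  |
| dusk | 0.010 M | 4.5 mM (held) | 30 s |  | 0 °C |
| dawn | 0.010 M | 4.5 mM (held) | 30 s |  | 25 °C |
| noon | 0.010 M | 4.5 mM (held) | 30 s |  | 50 °C |

    starting material + reagent → mono adduct (k1 = 20 /M/s, Ea1 = 44.0 kJ/mol)
    reagent + mono adduct → bis adduct (k2 = 46 /M/s, Ea2 = 45.0 kJ/mol)
    reagent + bis adduct → tris adduct (k3 = 20 /M/s, Ea3 = 41.0 kJ/mol)
    reagent + tris adduct → tetra adduct (k4 = 2.0 /M/s, Ea4 = 46.0 kJ/mol)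
    gas ⇌ reagent, rate k5*(csat - [reagent]) (k5 = 0.40 /s, csat = 4.5 mM)
    solid substrate ⇌ starting material, rate k6*(cs6 - [starting material]) while solid is left; crystals form when [starting material] > cs6 (cs6 = 7.0 mM, k6 = 0.44 /s)
    (constants at 50 °C)

- given per volume of solution although it is solid: solid substrate
- at the start none of reagent is dissolved
- the constants hold at 50 °C; other temperatures follow from the activation energies
- at the start none of the solid substrate is in solution
- what has only dissolved of solid substrate counts as not reacted

* which flask leads in share of mono adduct in all that became mono adduct or bis adduct or tris adduct or tetra adduct ("all alike" within 1.5 percentage points) (summer / dusk / dawn / noon / all alike)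
* share of mono adduct in all that became mono adduct or bis adduct or tris adduct or tetra adduct, summer
* share of mono adduct in all that became mono adduct or bis adduct or tris adduct or tetra adduct, dusk
* share of mono adduct in all that became mono adduct or bis adduct or tris adduct or tetra adduct, dawn
* share of mono adduct in all that became mono adduct or bis adduct or tris adduct or tetra adduct, noon

Two chemists argue over these flasks. The gas feeds reagent, the solid substrate feeds starting material, and reagent adds to starting material and then to each adduct in turn.

I freeze two things. Reagent stands at its saturation level 4.5 mM, and dissolved starting material stands near 70.0% of the charge while solid is left. Mono adduct is then fed steadily and lost by a pseudo-first-order step. Its life at full reagent, 4.83 s at noon, is the mono life: one over k2 times the saturation level. Reagent needs about 2.50 s to come up, so I call x the time after that lag divided by the mono life. Steady feed with that loss gives a share of one minus exp(−x), over x, and k1 cancels.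

At noon x is 5.69, and the share is 17.5%. In dusk the life is 104 s, and the share is 87.8%. In dawn the life is 19.7 s, and the share is 53.9%. For summer I reckon the hot stretch up to 15 s, which gives 35.7%. I keep that figure for the cold stretch, because step 1 and step 2 then run 20 and 21 times slower.

The other chemist objects that the reagent level will not stay frozen in the heat. At noon, step 1 by itself asks 35.0% of what the gas can bring, against 1.75% in dusk. The forecast is that side's: 57% for summer, 88% for dusk, 60% for dawn and 28% for noon, with dusk leading, and large exposure at noon, “where reagent supply also limits the rate”.

The simulation gives 44.2% for summer, 88.4% for dusk, 57.8% for dawn and 19.1% for noon, and dusk leads. Noon lies 8.9 percentage points below the forecast and 1.6 points above my figure. Summer lies 13 points below the forecast and 8.5 points above mine. Dawn goes the other way, 2.2 points from the forecast and 3.9 points from mine.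

Dusk keeps both frozen things, with reagent at 0.00441 M, starting material at 69.3% and solid at 22.6%. The objection holds in the hot stretch of summer. At 15.0 s reagent stands at 0.00280 M, which stretches the mono life to 7.76 s. That gives a share of 49.7%, and the flask then holds 46.5%, against my frozen 35.7%.

Take a repeat of noon at 35 °C. The mono life becomes 10.9 s, so x is 2.52 and the share comes to 36.5%. The flask gives 40.9%, with reagent at 0.00353 M and solid at 0% when it is read. Starting material holds the largest part of the charge at the end, 45.9%.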